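**Strategy.** Ring C of the upper flavan is disconnected across O1–C2 and C3–C4: an ortho-quinone methide spanning O1=C8a–C4a=C4 of ring A (C4 already bonded to C6 of the lower unit) plus a cis-1,2-dioxygenated two-carbon unit C2–C3. A chiral-acid-catalysed inverse-demand oxa-Diels–Alder reaction of this quinone methide, released from a 2-hydroxybenzhydrol, with (Z)-1,2-bis(benzyloxy)ethene closes ring C and sets C3 and C4 (3,4-cis). C2 arrives as a benzyl acetal; ring B is then installed there trans to O3, and the lower 4-ketone is reduced to the 3,4-cis diol before global hydrogenolysis. The key step exploits the 1,4-relationship of phenolic O1 and benzylic C4 through ring A.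

Key step: step 11

Remark (numbering): flavan numbering is used; the upper unit is unprimed (O1, C2, C3, C4, C4a–C8a), the lower unit is primed; ring A is the benzo ring, ring B the catechol ring, ring C the pyran ring.
Remark (descriptors): while O7' is benzylated (or silylated) the upper C4 is R by the priority rules, except in 21 (S); the same geometry is S in the target and in the free phenol F5.
Remark (assumptions): compounds 1, 4, 10, 11, 14 and 16 are taken to be commercial. The (R)-enantiomer of the acid catalyst in step 11 is assumed to give the (3S,4R) adduct; if the first run shows the opposite sense, the (S)-catalyst is used.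

**Step 1**
Reactants: 1 1-[4-(benzyloxy)-2-hydroxyphenyl]ethan-1-one
Product: 2 1-[4-(benzyloxy)-2-hydroxy-5-iodophenyl]ethan-1-one
Conditions: NIS, TFA (cat.), MeCN, rt
Reagents that add atoms: N-iodosuccinimide, O=C1CCC(=O)N1I
Why: Electrophilic aromatic iodination should go para to the free phenol (C5), which is activated by both oxygens and less hindered than C3 between them.

**Step 2**
Reactants: 2 1-[4-(benzyloxy)-2-hydroxy-5-iodophenyl]ethan-1-one
Product: 3 1-[4-(benzyloxy)-5-iodo-2-(methoxymethoxy)phenyl]ethan-1-one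
Conditions: NaH, MOMCl, THF–DMF, 0 °C → rt
Reagents that add atoms: chloromethyl methyl ether, COCCl
Why: Williamson O-alkylation of the sodium phenoxide masks the oxygen that later becomes O1', so that the enone can be epoxidised without oxidative cyclisation.

**Step 3**
Reactants: 3 1-[4-(benzyloxy)-5-iodo-2-(methoxymethoxy)phenyl]ethan-1-one; 4 3,4-bis(benzyloxy)benzaldehyde
Product: 5 (E)-chalcone
Conditions: KOH, EtOH–THF, rt
Reagents that add atoms: none
Why: Claisen–Schmidt condensation; E1cB dehydration of the aldol gives the conjugated E-enone.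

**Step 4**
Reactants: 5 (E)-chalcone
Product: 6 (αR,βS)-trans-epoxy ketone
Conditions: poly-L-leucine, urea·H2O2, DBU, THF, rt
Reagents that add atoms: hydrogen peroxide–urea, OO.NC(N)=O
Why: Juliá–Colonna epoxidation (nucleophilic Weitz–Scheffer epoxidation inside the helical poly-L-leucine) should deliver hydroperoxide to one enone face and give the (2R,3S)-oxirane, the known sense for chalcones with the L-polymer.

**Step 5**
Reactants: 6 (αR,βS)-trans-epoxy ketone
Product: 7 (2R,3R)-7-(benzyloxy)-2-[3,4-bis(benzyloxy)phenyl]-3-hydroxy-6-iodochroman-4-one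
Conditions: conc. HCl, MeOH–THF, 50 °C
Reagents that add atoms: none
Why: Acid removes the MOM group and the freed phenol opens the epoxide at the benzylic carbon (6-endo, inversion at C2', C3' untouched); the 2,3-trans dihydroflavonol is also the thermodynamic isomer.

**Step 6**
Reactants: 7 (2R,3R)-dihydroflavonol
Product: 8 (2R,3R)-3,7-bis(benzyloxy)-2-[3,4-bis(benzyloxy)phenyl]-6-iodochroman-4-one
Conditions: benzyl 2,2,2-trichloroacetimidate, TfOH (cat.), CH2Cl2–cyclohexane, 0 °C → rt
Reagents that add atoms: benzyl 2,2,2-trichloroacetimidate, N=C(OCc1ccccc1)C(Cl)(Cl)Cl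
Why: Acid-catalysed imidate benzylation protects the 3'-OH without base, which would ring-open and racemise the flavanone.

**Step 7**
Reactants: 8 (2R,3R)-6-iodoflavanone
Product: 9 (2R,3R)-3,7-bis(benzyloxy)-2-[3,4-bis(benzyloxy)phenyl]-4-oxochroman-6-carbaldehyde
Conditions: Pd(PPh3)4 (5 mol %), CO (3 atm), Bu3SnH (slow addition), toluene, 50 °C
Reagents that add atoms: carbon monoxide, [C-]#[O+]
Why: Palladium-catalysed reductive carbonylation of the aryl iodide (oxidative addition, CO insertion, hydride transfer from tin, reductive elimination) is base-free and leaves the ketone and both stereocentres untouched.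

**Step 8**
Reactants: 10 (benzyloxy)acetaldehyde; 11 benzyloxytrimethylsilane
Product: 13 (Z)-1,2-bis(benzyloxy)ethene, via 1,1,2-tris(benzyloxy)ethane 12 (not isolated)
Conditions: TMSOTf (cat.), CH2Cl2, −78 °C; then TMSOTf (1.2 equiv), i-Pr2NEt, −20 °C → rt
Reagents that add atoms: none
Why: Silyl-triflate-catalysed acetalisation with the silyl ether is followed in the same flask by silyl-triflate/amine elimination of the acetal to the enol ether; the Z isomer should predominate (cis preference of vicinal dialkoxyalkenes) and is separated from E on base-washed silica.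

**Step 9**
Reactants: 14 [3,4-bis(benzyloxy)phenyl]boronic acid
Product: 15 potassium [3,4-bis(benzyloxy)phenyl]trifluoroborate
Conditions: KHF2 (aq.), MeOH, rt
Reagents that add atoms: potassium hydrogen difluoride, [K+].[F-].F
Why: Standard conversion of a boronic acid into its crystalline trifluoroborate salt.

**Step 10**
Reactants: 9 lower-unit aldehyde; 16 3-(benzyloxy)phenol
Product: 18 2-hydroxybenzhydrol (carbinol epimers), via bromomagnesium 3-(benzyloxy)phenoxide 17 (not isolated)
Conditions: EtMgBr, Et2O, 0 °C; then 9, CH2Cl2, rt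
Reagents that add atoms: none
Why: Ortho-specific hydroxyalkylation of a magnesium phenoxide: the aldehyde bound to magnesium is attacked by the ortho carbon para to OBn through a six-membered transition state; the ketone does not react, and the new carbinol centre is uncontrolled and is erased in step 11.

**Step 11**
Reactants: 18 2-hydroxybenzhydrol; 13 (Z)-1,2-bis(benzyloxy)ethene
Product: 20 all-cis (2R,3S,4R) cycloadduct, via ortho-quinone methide 19 (not isolated)
Conditions: (R)-3,3'-bis(2,4,6-triisopropylphenyl)-1,1'-binaphthyl-2,2'-diyl hydrogen phosphate (10 mol %), 13 (3 equiv), 5 Å MS, toluene, 0 °C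
Reagents that add atoms: none
Why: The chiral acid ionises the doubly donor-stabilised benzhydrol (loss of water) to the hydrogen-bonded (E)-ortho-quinone methide 19, whose O1=C8a–C4a=C4 oxadiene undergoes an asynchronous inverse-electron-demand oxa-Diels–Alder reaction with the electron-rich enediol diether 13, C3–C4 bond formation leading and O1–C2 closure following within the ion pair. The closest known reaction type is the chiral phosphoric acid catalysed [4+2] cycloaddition of quinone methides generated in situ from 2-hydroxybenzhydrols with enol ethers, enamides and styrenes. Ring C is closed by the cycloaddition itself, a [4+2] annulation onto ring A in which both new bonds form on one face of the dienophile. C2 and C3 are cis because the Z geometry of 13 is transferred stereospecifically; C3 and C4 are cis because in the endo transition state both benzyloxy groups lie under the dienone while the C4 aryl group occupies the outside position of the E-quinone methide, as with 2,3-dihydrofuran and other cis enol ethers. The absolute configuration at C3 and C4 is set by the phosphate bound to O1, whose 3,3'-aryl groups shield one face of C4; the remote lower-unit stereocentres exert no control, so attack on the minor face gives a diastereomer that is removed by chromatography. Regiochemistry is moot because 13 is symmetric, only O1 can close the ring because O7' is benzylated, and the 4'-ketone deactivates the lower ring A and prevents ionisation at C4', while the excess of 13 outcompetes attack by ring A of a second molecule.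

**Step 12**
Reactants: 20 all-cis cycloadduct; 15 potassium [3,4-bis(benzyloxy)phenyl]trifluoroborate
Product: 22 octabenzyl biflavanoid ketone, via oxocarbenium ion 21 (not isolated)
Conditions: 15 (2 equiv), BF3·OEt2 (3 equiv), CH2Cl2–MeCN, −40 → 0 °C
Reagents that add atoms: none
Why: BF3 strips fluoride from 15 to give the aryldifluoroborane, which ionises the C2 benzyl acetal to oxocarbenium ion 21 and transfers its aryl group to C2 (Lewis-acid coupling of mixed acetals with aryltrifluoroborates); the aryl should enter anti to the cis C3–OBn and C4–aryl groups, giving the 2,3-trans (2R) flavan with equatorial ring B, and the O1–C2 bond is never broken.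

**Step 13**
Reactants: 22 octabenzyl biflavanoid ketone
Product: 23 octabenzyl (2'R,3'S,4'S)-4'-ol
Conditions: LiBH(s-Bu)3, THF, −78 °C; then H2O
Reagents that add atoms: none
Why: The bulky trialkylborohydride attacks the chromanone carbonyl from the equatorial direction, giving the axial 4'-OH cis to the equatorial 3'-OBn (3',4'-cis diol pattern); low temperature avoids enolisation of the flavanone.

**Step 14**
Reactants: 23 octabenzyl 4'-ol
Product: 24 CNP0280090.1
Conditions: H2 (1 atm), Pd(OH)2/C, EtOAc–MeOH, rt, acid-free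
Reagents that add atoms: none
Why: Hydrogenolysis cleaves the six aryl and two alkyl benzyl ethers; under neutral conditions the benzylic C4'–OH and the C2–O1 bonds should persist, as they do when dihydroflavonols are hydrogenated to flavan-3,4-diols.

**Compound list**

1 | 1-[4-(benzyloxy)-2-hydroxyphenyl]ethan-1-one | CC(=O)c1ccc(OCc2ccccc2)cc1O | starting material
2 | 1-[4-(benzyloxy)-2-hydroxy-5-iodophenyl]ethan-1-one | CC(=O)c1cc(I)c(OCc2ccccc2)cc1O | intermediate
3 | 1-[4-(benzyloxy)-5-iodo-2-(methoxymethoxy)phenyl]ethan-1-one | CC(=O)c1cc(I)c(OCc2ccccc2)cc1OCOC | intermediate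
4 | 3,4-bis(benzyloxy)benzaldehyde | O=Cc1ccc(OCc2ccccc2)c(OCc2ccccc2)c1 | starting material
5 | (E)-1-[4-(benzyloxy)-5-iodo-2-(methoxymethoxy)phenyl]-3-[3,4-bis(benzyloxy)phenyl]prop-2-en-1-one | O=C(/C=C/c1ccc(OCc2ccccc2)c(OCc2ccccc2)c1)c1cc(I)c(OCc2ccccc2)cc1OCOC | intermediate
6 | [4-(benzyloxy)-5-iodo-2-(methoxymethoxy)phenyl]{(2R,3S)-3-[3,4-bis(benzyloxy)phenyl]oxiran-2-yl}methanone | O=C(c1cc(I)c(OCc2ccccc2)cc1OCOC)[C@@H]1O[C@H]1c1ccc(OCc2ccccc2)c(OCc2ccccc2)c1 | intermediate
7 | (2R,3R)-7-(benzyloxy)-2-[3,4-bis(benzyloxy)phenyl]-3-hydroxy-6-iodo-2,3-dihydro-4H-chromen-4-one | Ic1cc2c(cc1OCc1ccccc1)O[C@H](c1ccc(OCc3ccccc3)c(OCc3ccccc3)c1)[C@@H](O)C2=O | intermediate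
8 | (2R,3R)-3,7-bis(benzyloxy)-2-[3,4-bis(benzyloxy)phenyl]-6-iodo-2,3-dihydro-4H-chromen-4-one | Ic1cc2c(cc1OCc1ccccc1)O[C@H](c1ccc(OCc3ccccc3)c(OCc3ccccc3)c1)[C@@H](OCc1ccccc1)C2=O | intermediate
9 | (2R,3R)-3,7-bis(benzyloxy)-2-[3,4-bis(benzyloxy)phenyl]-4-oxo-3,4-dihydro-2H-chromene-6-carbaldehyde | O=Cc1cc2c(cc1OCc1ccccc1)O[C@H](c1ccc(OCc3ccccc3)c(OCc3ccccc3)c1)[C@@H](OCc1ccccc1)C2=O | intermediate
10 | (benzyloxy)acetaldehyde | O=CCOCc1ccccc1 | starting material
11 | benzyloxytrimethylsilane | C[Si](C)(C)OCc1ccccc1 | starting material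
12 | 1,1,2-tris(benzyloxy)ethane | C(OCc1ccccc1)C(OCc1ccccc1)OCc1ccccc1 | intermediate (not isolated)
13 | (Z)-1,2-bis(benzyloxy)ethene | c1ccccc1CO/C=C\OCc1ccccc1 | intermediate
14 | [3,4-bis(benzyloxy)phenyl]boronic acid | OB(O)c1ccc(OCc2ccccc2)c(OCc2ccccc2)c1 | starting material
15 | potassium [3,4-bis(benzyloxy)phenyl]trifluoroborate | [K+].F[B-](F)(F)c1ccc(OCc2ccccc2)c(OCc2ccccc2)c1 | intermediate
16 | 3-(benzyloxy)phenol | Oc1cccc(OCc2ccccc2)c1 | starting material
17 | bromomagnesium 3-(benzyloxy)phenoxide | Br[Mg]Oc1cccc(OCc2ccccc2)c1 | intermediate (not isolated)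
18 | (2R,3R)-3,7-bis(benzyloxy)-2-[3,4-bis(benzyloxy)phenyl]-6-{[4-(benzyloxy)-2-hydroxyphenyl](hydroxy)methyl}-2,3-dihydro-4H-chromen-4-one, both carbinol epimers | OC(c1ccc(OCc2ccccc2)cc1O)c1cc2c(cc1OCc1ccccc1)O[C@H](c1ccc(OCc3ccccc3)c(OCc3ccccc3)c1)[C@@H](OCc1ccccc1)C2=O | intermediate
19 | (2R,3R)-3,7-bis(benzyloxy)-2-[3,4-bis(benzyloxy)phenyl]-6-{(E)-[4-(benzyloxy)-6-oxocyclohexa-2,4-dien-1-ylidene]methyl}-2,3-dihydro-4H-chromen-4-one (ortho-quinone methide) | O=C1C=C(OCc2ccccc2)C=C/C1=C\c1cc2c(cc1OCc1ccccc1)O[C@H](c1ccc(OCc3ccccc3)c(OCc3ccccc3)c1)[C@@H](OCc1ccccc1)C2=O | intermediate (not isolated)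
20 | (2R,3R)-3,7-bis(benzyloxy)-2-[3,4-bis(benzyloxy)phenyl]-6-[(2R,3S,4R)-2,3,7-tris(benzyloxy)-3,4-dihydro-2H-chromen-4-yl]-2,3-dihydro-4H-chromen-4-one (2,3-cis-3,4-cis acetal) | c1ccccc1COc1ccc2c(c1)O[C@@H](OCc1ccccc1)[C@@H](OCc1ccccc1)[C@H]2c1cc2c(cc1OCc1ccccc1)O[C@H](c1ccc(OCc3ccccc3)c(OCc3ccccc3)c1)[C@@H](OCc1ccccc1)C2=O | intermediate
21 | (3S,4S)-3,7-bis(benzyloxy)-4-{(2R,3R)-3,7-bis(benzyloxy)-2-[3,4-bis(benzyloxy)phenyl]-4-oxochroman-6-yl}-3,4-dihydrochromenylium (oxocarbenium ion) | c1ccccc1COc1ccc2c(c1)[O+]=C[C@@H](OCc1ccccc1)[C@H]2c1cc2c(cc1OCc1ccccc1)O[C@H](c1ccc(OCc3ccccc3)c(OCc3ccccc3)c1)[C@@H](OCc1ccccc1)C2=O | intermediate (not isolated)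
22 | (2R,3R)-3,7-bis(benzyloxy)-2-[3,4-bis(benzyloxy)phenyl]-6-{(2R,3S,4R)-3,7-bis(benzyloxy)-2-[3,4-bis(benzyloxy)phenyl]-3,4-dihydro-2H-chromen-4-yl}-2,3-dihydro-4H-chromen-4-one | c1ccccc1COc1ccc2c(c1)O[C@H](c1ccc(OCc3ccccc3)c(OCc3ccccc3)c1)[C@@H](OCc1ccccc1)[C@H]2c1cc2c(cc1OCc1ccccc1)O[C@H](c1ccc(OCc3ccccc3)c(OCc3ccccc3)c1)[C@@H](OCc1ccccc1)C2=O | intermediate
23 | (2R,3S,4S)-3,7-bis(benzyloxy)-2-[3,4-bis(benzyloxy)phenyl]-6-{(2R,3S,4R)-3,7-bis(benzyloxy)-2-[3,4-bis(benzyloxy)phenyl]-3,4-dihydro-2H-chromen-4-yl}-3,4-dihydro-2H-chromen-4-ol | c1ccccc1COc1ccc2c(c1)O[C@H](c1ccc(OCc3ccccc3)c(OCc3ccccc3)c1)[C@@H](OCc1ccccc1)[C@H]2c1cc2c(cc1OCc1ccccc1)O[C@H](c1ccc(OCc3ccccc3)c(OCc3ccccc3)c1)[C@@H](OCc1ccccc1)[C@H]2O | intermediate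
24 | CNP0280090.1, (2R,3S,4S)-2-(3,4-dihydroxyphenyl)-6-[(2R,3S,4S)-2-(3,4-dihydroxyphenyl)-3,7-dihydroxy-3,4-dihydro-2H-chromen-4-yl]-3,4-dihydro-2H-chromene-3,4,7-triol | Oc1ccc2c(c1)O[C@H](c1ccc(O)c(O)c1)[C@@H](O)[C@H]2c1cc2c(cc1O)O[C@H](c1ccc(O)c(O)c1)[C@@H](O)[C@H]2O | target

**Step count.** Total: 14 steps. Longest linear sequence: 12 steps (steps 1–7, then 10–14, from compound 1).

**Steps most likely to fail**

Step 11 (key step). The acid catalyst may discriminate poorly between the two faces of the quinone methide, since the dienophile has no hydrogen-bond donor. The endo preference may also erode, and the cation may be diverted by acetal formation with the enol ether or by attack of ring A of another molecule. Fallback, setting out from 18: condensation with phenylboronic acid (toluene, azeotropic removal of water) would give the cyclic boronate (2R,3R)-3,7-bis(benzyloxy)-6-[7-(benzyloxy)-2-phenyl-4H-1,3,2-benzodioxaborinin-4-yl]-2-[3,4-bis(benzyloxy)phenyl]chroman-4-one F1. Heating F1 with 13 in toluene (100 °C) releases the same quinone methide 19 without acid, and the uncatalysed endo cycloaddition should give 20 together with its upper-unit (2S,3R,4S) diastereomer F2. Because the lower unit is enantiopure the two are diastereomers and are separated by chromatography; the route is rejoined at 20.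

Step 12. The aryl group may be delivered within the ion pair to the face that the benzyloxy group left (wrong C2 configuration), the oxocarbenium ion may lose H3 to give an enol ether, or it may alkylate ring A of another molecule. Fallback, setting out from 20: bromotrimethylsilane (CH2Cl2, −20 °C) would exchange the anomeric benzyloxy group for bromide to give the 2-bromochroman (2R,3R)-3,7-bis(benzyloxy)-2-[3,4-bis(benzyloxy)phenyl]-6-[(3S,4R)-3,7-bis(benzyloxy)-2-bromo-3,4-dihydro-2H-chromen-4-yl]chroman-4-one F3. Nickel-catalysed Negishi coupling (NiCl2·DME, 4,4'-di-tert-butyl-2,2'-bipyridine, THF–DMA, 0 °C → rt) with [3,4-bis(benzyloxy)phenyl]zinc bromide F4 would then install ring B. F4 is made from commercial 4-bromo-1,2-bis(benzyloxy)benzene with i-PrMgCl·LiCl and then ZnBr2. The coupling runs through a C2 radical that is arylated trans to the C3 substituent, tolerates the ketone, and returns to the route at 22.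

Step 14. The electron-rich benzylic C4'–OH may be hydrogenolysed, or the acid-labile flavan-3,4-diol may ionise and oligomerise during the long reduction needed for eight benzyl ethers. Fallback, setting out from 22: hydrogenolysis is done first (H2, Pd(OH)2/C, EtOAc–MeOH), where no benzylic hydroxyl is present, to give the free octahydroxy ketone (2R,3R)-2-(3,4-dihydroxyphenyl)-6-[(2R,3S,4S)-2-(3,4-dihydroxyphenyl)-3,7-dihydroxy-3,4-dihydro-2H-chromen-4-yl]-3,7-dihydroxy-2,3-dihydro-4H-chromen-4-one F5. TBSOTf and 2,6-lutidine (CH2Cl2) would give its octakis(tert-butyldimethylsilyl) ether F6, and LiBH(s-Bu)3 (THF, −78 °C) the 3',4'-cis alcohol, the octakis(tert-butyldimethylsilyl) ether of the target F7. Et3N·3HF (THF–MeCN, rt) then removes the silyl groups without hydrogen or strong acid and returns to the route at 24.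

**Further compounds**

F1 | step 11 | (2R,3R)-3,7-bis(benzyloxy)-6-[7-(benzyloxy)-2-phenyl-4H-1,3,2-benzodioxaborinin-4-yl]-2-[3,4-bis(benzyloxy)phenyl]chroman-4-one | B1(c2ccccc2)Oc2cc(OCc3ccccc3)ccc2C(O1)c1cc2c(cc1OCc1ccccc1)O[C@H](c1ccc(OCc3ccccc3)c(OCc3ccccc3)c1)[C@@H](OCc1ccccc1)C2=O
F2 | step 11 | (2R,3R)-3,7-bis(benzyloxy)-2-[3,4-bis(benzyloxy)phenyl]-6-[(2S,3R,4S)-2,3,7-tris(benzyloxy)-3,4-dihydro-2H-chromen-4-yl]chroman-4-one | c1ccccc1COc1ccc2c(c1)O[C@H](OCc1ccccc1)[C@H](OCc1ccccc1)[C@@H]2c1cc2c(cc1OCc1ccccc1)O[C@H](c1ccc(OCc3ccccc3)c(OCc3ccccc3)c1)[C@@H](OCc1ccccc1)C2=O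
F3 | step 12 | (2R,3R)-3,7-bis(benzyloxy)-2-[3,4-bis(benzyloxy)phenyl]-6-[(3S,4R)-3,7-bis(benzyloxy)-2-bromo-3,4-dihydro-2H-chromen-4-yl]chroman-4-one, both C2 epimers | c1ccccc1COc1ccc2c(c1)OC(Br)[C@@H](OCc1ccccc1)[C@H]2c1cc2c(cc1OCc1ccccc1)O[C@H](c1ccc(OCc3ccccc3)c(OCc3ccccc3)c1)[C@@H](OCc1ccccc1)C2=O
F4 | step 12 | [3,4-bis(benzyloxy)phenyl]zinc bromide | Br[Zn]c1ccc(OCc2ccccc2)c(OCc2ccccc2)c1
F5 | step 14 | (2R,3R)-2-(3,4-dihydroxyphenyl)-6-[(2R,3S,4S)-2-(3,4-dihydroxyphenyl)-3,7-dihydroxy-3,4-dihydro-2H-chromen-4-yl]-3,7-dihydroxy-2,3-dihydro-4H-chromen-4-one | Oc1ccc2c(c1)O[C@H](c1ccc(O)c(O)c1)[C@@H](O)[C@H]2c1cc2c(cc1O)O[C@H](c1ccc(O)c(O)c1)[C@@H](O)C2=O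
F6 | step 14 | octakis(tert-butyldimethylsilyl) ether of F5 | CC(C)(C)[Si](C)(C)Oc1ccc2c(c1)O[C@H](c1ccc(O[Si](C)(C)C(C)(C)C)c(O[Si](C)(C)C(C)(C)C)c1)[C@@H](O[Si](C)(C)C(C)(C)C)[C@H]2c1cc2c(cc1O[Si](C)(C)C(C)(C)C)O[C@H](c1ccc(O[Si](C)(C)C(C)(C)C)c(O[Si](C)(C)C(C)(C)C)c1)[C@@H](O[Si](C)(C)C(C)(C)C)C2=O
F7 | step 14 | octakis(tert-butyldimethylsilyl) ether of 24 (all hydroxyls except the 4'-OH silylated) | CC(C)(C)[Si](C)(C)Oc1ccc2c(c1)O[C@H](c1ccc(O[Si](C)(C)C(C)(C)C)c(O[Si](C)(C)C(C)(C)C)c1)[C@@H](O[Si](C)(C)C(C)(C)C)[C@H]2c1cc2c(cc1O[Si](C)(C)C(C)(C)C)O[C@H](c1ccc(O[Si](C)(C)C(C)(C)C)c(O[Si](C)(C)C(C)(C)C)c1)[C@@H](O[Si](C)(C)C(C)(C)C)[C@H]2O
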